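The pyranone ring B is disconnected at its two bonds to the arene, O1–C8a and C4–C4a, which sit on adjacent carbons of ring A. This reveals a hexasubstituted aryne (C4a≡C8a) and the O1–C2–C3–C4 unit as a syn-aldol-derived β-hydroxy Weinreb amide carrying both ring stereocentres. In one operation the alkoxide adds to C8a (directed by the C5 oxygen next to C4a) and the resulting C4a carbanion closes onto the amide carbonyl, giving the cis-chromanone without ever exposing C3 to base as a ketone. The aryne precursor is an o-silylaryl triflate already bearing the prenyl group and the (R)-hexanoate side chain.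

Key step: step 10

Remark: the labels O1, C2, C3, C4, C4a, C5 to C8 and C8a in the Why lines are the chromanone labels of the target, used for the corresponding atoms of every intermediate; ring A is the arene and ring B the pyranone. Locants inside compound names are those of the compound itself.

Step 1
Reactants: 1 (S)-4-benzyl-3-propanoyl-1,3-oxazolidin-2-one; 2 acetaldehyde
Product: 3 (S)-4-benzyl-3-[(2S,3R)-3-hydroxy-2-methylbutanoyl]-1,3-oxazolidin-2-one
Conditions: Bu2BOTf, iPr2NEt, CH2Cl2, −78 to 0 °C; then pH 7 buffer, MeOH, 30% H2O2, 0 °C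
Reagents that add atoms: none
Why: Evans syn-aldol reaction; the Z-boron enolate reacts through a chair Zimmerman–Traxler transition state in which the (S)-benzyl group of the auxiliary blocks one enolate face, which sets (2S,3R), the later C3 and C2 of ring B.

Step 2
Reactants: 3 (S)-4-benzyl-3-[(2S,3R)-3-hydroxy-2-methylbutanoyl]-1,3-oxazolidin-2-one
Product: 4 (2S,3R)-3-hydroxy-N-methoxy-N,2-dimethylbutanamide
Conditions: MeNH(OMe)·HCl, AlMe3, CH2Cl2, −15 to 0 °C; then aqueous potassium sodium tartrate
Reagents that add atoms: N,O-dimethylhydroxylamine hydrochloride, CNOC.Cl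
Why: Weinreb aminolysis of an Evans aldol adduct by the aluminium amide; the free β-hydroxyl directs attack to the exocyclic carbonyl and neither stereocentre is touched.

Step 3
Reactants: 5 phloroglucinol
Product: 6 3,5-bis(methoxymethoxy)phenol
Conditions: MOMCl (2 equiv), iPr2NEt, CH2Cl2/DMF, 0 °C to rt; chromatographic separation
Reagents that add atoms: chloromethyl methyl ether, COCCl
Why: Williamson-type O-alkylation of the threefold-symmetric triol; with two equivalents the bis-ether should be the main component of a statistical mixture, and the mono- and tris-ethers can be separated and recycled.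

Step 4
Reactants: 6 3,5-bis(methoxymethoxy)phenol
Product: 7 [3,5-bis(methoxymethoxy)phenoxy]tri(propan-2-yl)silane
Conditions: iPr3SiCl, imidazole, DMF, rt
Reagents that add atoms: chlorotri(propan-2-yl)silane, CC(C)[Si](Cl)(C(C)C)C(C)C
Why: Standard phenol silylation; the bulky silyl ether masks the acidic OH and is a poor directing group, which leaves the carbon between the two OMOM groups as the preferred lithiation site.

Step 5
Reactants: 7 [3,5-bis(methoxymethoxy)phenoxy]tri(propan-2-yl)silane; 8 prenyl bromide (1-bromo-3-methylbut-2-ene)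
Product: 10 3,5-bis(methoxymethoxy)-4-(3-methylbut-2-en-1-yl)phenol, via prenylated aryl silyl ether 9 (not isolated)
Conditions: n-BuLi, THF, 0 °C; CuBr·SMe2 (20 mol %), 8, −78 °C to rt; then Bu4NF, rt
Reagents that add atoms: none
Why: Directed ortho-metalation at the carbon flanked by two OMOM groups (cooperative coordination), copper-mediated SN2 allylation by prenyl bromide, then fluoride desilylation in the same flask; this places the prenyl group at C6 and leaves a symmetric phenol.

Step 6
Reactants: 10 3,5-bis(methoxymethoxy)-4-(3-methylbut-2-en-1-yl)phenol; 11 (E)-hex-2-enal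
Product: 12 (4R)-5,7-bis(methoxymethoxy)-6-(3-methylbut-2-en-1-yl)-4-propylchroman-2-ol (both epimers at the lactol carbon)
Conditions: (S)-α,α-diphenylprolinol trimethylsilyl ether (20 mol %), PhCO2H (20 mol %), toluene, 0 °C
Reagents that add atoms: none
Why: Iminium-catalysed Friedel–Crafts conjugate addition of the phenol ortho carbon (para position blocked, the two ortho positions equivalent) followed by hemiacetal formation; the diphenyl(silyloxy)methyl group of the (S)-catalyst shields one face of the E-iminium ion, so the arene should add to the other face and set the (R) benzylic centre.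

Step 7
Reactants: 12 (4R)-5,7-bis(methoxymethoxy)-6-(3-methylbut-2-en-1-yl)-4-propylchroman-2-ol
Product: 13 (4R)-5,7-bis(methoxymethoxy)-6-(3-methylbut-2-en-1-yl)-4-propylchroman-2-one
Conditions: Pr4N[RuO4] (5 mol %), N-methylmorpholine N-oxide, 4 Å sieves, CH2Cl2, rt
Reagents that add atoms: none
Why: Ley–Griffith oxidation of a lactol to the lactone under neutral conditions that should leave the MOM ethers and the trisubstituted alkene alone.

Step 8
Reactants: 13 (4R)-5,7-bis(methoxymethoxy)-6-(3-methylbut-2-en-1-yl)-4-propylchroman-2-one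
Product: 15 methyl (3R)-3-[2-hydroxy-3-iodo-4,6-bis(methoxymethoxy)-5-(3-methylbut-2-en-1-yl)phenyl]hexanoate, via ring-opened phenol ester 14 (not isolated)
Conditions: NaOMe, MeOH, 0 °C; then N-iodosuccinimide, −20 °C; AcOH
Reagents that add atoms: sodium methoxide, C[O-].[Na+]; N-iodosuccinimide, O=C1CCC(=O)N1I
Why: Methanolysis of the aryl lactone is driven by phenoxide formation, and the phenoxide then undergoes electrophilic aromatic iodination at the only free ring position (C4a, ortho to O−) faster than the prenyl alkene reacts.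

Step 9
Reactants: 15 methyl (3R)-3-[2-hydroxy-3-iodo-4,6-bis(methoxymethoxy)-5-(3-methylbut-2-en-1-yl)phenyl]hexanoate
Product: 18 methyl (3R)-3-[4,6-bis(methoxymethoxy)-5-(3-methylbut-2-en-1-yl)-2-(trifluoromethylsulfonyloxy)-3-(trimethylsilyl)phenyl]hexanoate, via aryl trimethylsilyl ether 16 (not isolated), via C-silylated phenol 17 (not isolated)
Conditions: (Me3Si)2NH, THF, 40 °C, then evaporation; n-BuLi, THF, −100 °C; Tf2O, −100 to −78 °C
Reagents that add atoms: hexamethyldisilazane, C[Si](C)(C)N[Si](C)(C)C; trifluoromethanesulfonic anhydride, O=S(=O)(OS(=O)(=O)C(F)(F)F)C(F)(F)F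
Why: Standard preparation of an o-silylaryl triflate: O-silylation, iodine–lithium exchange at −100 °C (expected to outrun attack on the methyl ester), retro-Brook 1,3-O→C silyl migration and trapping of the lithium phenoxide of 17 with Tf2O.

Step 10
Reactants: 18 methyl (3R)-3-[4,6-bis(methoxymethoxy)-5-(3-methylbut-2-en-1-yl)-2-(trifluoromethylsulfonyloxy)-3-(trimethylsilyl)phenyl]hexanoate; 4 (2S,3R)-3-hydroxy-N-methoxy-N,2-dimethylbutanamide
Product: 21 methyl (3R)-3-[(2R,3S)-5,7-bis(methoxymethoxy)-2,3-dimethyl-6-(3-methylbut-2-en-1-yl)-4-oxochroman-8-yl]hexanoate, via aryne 19 (not isolated), via hemiaminal potassium salt 20 (not isolated)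
Conditions: 4 (2 equiv), KH, 18-crown-6, THF, 0 °C; then 18, CsF, −40 to 0 °C; AcOH, −40 °C
Reagents that add atoms: none
Why: Proposed new method: fluoride attacks silicon in 18 and triflate is lost to give aryne 19; the potassium alkoxide of 4 adds to C8a and the aryl carbanion formed at C4a attacks the Weinreb amide carbonyl to give the hemiaminal salt 20, which should collapse to the ketone only on the acidic quench. The closest known reaction type is the fluoride-induced aryne annulation of methyl salicylates to xanthones (O-arylation then intramolecular acyl substitution), together with the O-arylation of aliphatic alcohols by arynes; an aliphatic β-hydroxy amide has not been used in this way. Ring B is closed by intermolecular C–O bond formation followed by 6-exo-trig attack of the C4a carbanion on the amide C=O. No stereocentre is made: C2 and C3 come from the aldol of step 1, no bond to them is formed or broken, and C3 stays next to a tetrahedral carbon (not a ketone) as long as base is present, which protects the cis relationship. The step needs regioselective addition to the unsymmetrical aryne, secured by the C5 OMOM group whose inductive effect directs the nucleophile to the distal carbon C8a and places the charge on C4a; it also needs acyl capture to beat protonation, secured by the absence of any O–H or N–H acid (KH as base) and the six-membered transition state.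

Step 11
Reactants: 21 methyl (3R)-3-[(2R,3S)-5,7-bis(methoxymethoxy)-2,3-dimethyl-6-(3-methylbut-2-en-1-yl)-4-oxochroman-8-yl]hexanoate
Product: 22 methyl (3R)-3-[(2R,3S)-5,7-dihydroxy-2,3-dimethyl-6-(3-methylbut-2-en-1-yl)-4-oxochroman-8-yl]hexanoate (CNP0068017.1)
Conditions: 2 M HCl in MeOH, rt; cold aqueous NaHCO3 work-up
Reagents that add atoms: none
Why: Acid-catalysed acetal exchange of both MOM ethers to dimethoxymethane; methanol as solvent keeps the side chain as its methyl ester (no lactonisation onto the C7 hydroxyl), and mild acid at room temperature should neither enolise C3 nor cyclise the prenyl group onto a neighbouring phenol.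

Compound list
1 | (S)-4-benzyl-3-propanoyl-1,3-oxazolidin-2-one | CCC(=O)N1[C@@H](Cc2ccccc2)COC1=O | starting material
2 | acetaldehyde | CC=O | starting material
3 | (S)-4-benzyl-3-[(2S,3R)-3-hydroxy-2-methylbutanoyl]-1,3-oxazolidin-2-one | C[C@@H](O)[C@H](C)C(=O)N1[C@@H](Cc2ccccc2)COC1=O | intermediate
4 | (2S,3R)-3-hydroxy-N-methoxy-N,2-dimethylbutanamide | C[C@@H](O)[C@H](C)C(=O)N(C)OC | intermediate
5 | phloroglucinol (benzene-1,3,5-triol) | Oc1cc(O)cc(O)c1 | starting material
6 | 3,5-bis(methoxymethoxy)phenol | COCOc1cc(O)cc(OCOC)c1 | intermediate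
7 | [3,5-bis(methoxymethoxy)phenoxy]tri(propan-2-yl)silane | COCOc1cc(OCOC)cc(O[Si](C(C)C)(C(C)C)C(C)C)c1 | intermediate
8 | prenyl bromide (1-bromo-3-methylbut-2-ene) | CC(C)=CCBr | starting material
9 | [3,5-bis(methoxymethoxy)-4-(3-methylbut-2-en-1-yl)phenoxy]tri(propan-2-yl)silane | COCOc1cc(O[Si](C(C)C)(C(C)C)C(C)C)cc(OCOC)c1CC=C(C)C | intermediate
10 | 3,5-bis(methoxymethoxy)-4-(3-methylbut-2-en-1-yl)phenol | COCOc1cc(O)cc(OCOC)c1CC=C(C)C | intermediate
11 | (E)-hex-2-enal | CCC/C=C/C=O | starting material
12 | (4R)-5,7-bis(methoxymethoxy)-6-(3-methylbut-2-en-1-yl)-4-propylchroman-2-ol (both lactol epimers) | CCC[C@@H]1CC(O)Oc2cc(OCOC)c(CC=C(C)C)c(OCOC)c21 | intermediate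
13 | (4R)-5,7-bis(methoxymethoxy)-6-(3-methylbut-2-en-1-yl)-4-propylchroman-2-one | CCC[C@@H]1CC(=O)Oc2cc(OCOC)c(CC=C(C)C)c(OCOC)c21 | intermediate
14 | methyl (3R)-3-[2-hydroxy-4,6-bis(methoxymethoxy)-5-(3-methylbut-2-en-1-yl)phenyl]hexanoate (formed as its sodium phenoxide) | CCC[C@H](CC(=O)OC)c1c(O)cc(OCOC)c(CC=C(C)C)c1OCOC | intermediate
15 | methyl (3R)-3-[2-hydroxy-3-iodo-4,6-bis(methoxymethoxy)-5-(3-methylbut-2-en-1-yl)phenyl]hexanoate | CCC[C@H](CC(=O)OC)c1c(O)c(I)c(OCOC)c(CC=C(C)C)c1OCOC | intermediate
16 | methyl (3R)-3-[3-iodo-4,6-bis(methoxymethoxy)-5-(3-methylbut-2-en-1-yl)-2-(trimethylsilyloxy)phenyl]hexanoate | CCC[C@H](CC(=O)OC)c1c(O[Si](C)(C)C)c(I)c(OCOC)c(CC=C(C)C)c1OCOC | intermediate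
17 | methyl (3R)-3-[2-hydroxy-4,6-bis(methoxymethoxy)-5-(3-methylbut-2-en-1-yl)-3-(trimethylsilyl)phenyl]hexanoate (formed as its lithium phenoxide) | CCC[C@H](CC(=O)OC)c1c(O)c([Si](C)(C)C)c(OCOC)c(CC=C(C)C)c1OCOC | intermediate
18 | methyl (3R)-3-[4,6-bis(methoxymethoxy)-5-(3-methylbut-2-en-1-yl)-2-(trifluoromethylsulfonyloxy)-3-(trimethylsilyl)phenyl]hexanoate | CCC[C@H](CC(=O)OC)c1c(OS(=O)(=O)C(F)(F)F)c([Si](C)(C)C)c(OCOC)c(CC=C(C)C)c1OCOC | intermediate
19 | methyl (3R)-3-[2,3-didehydro-4,6-bis(methoxymethoxy)-5-(3-methylbut-2-en-1-yl)phenyl]hexanoate (aryne, C4a≡C8a) | CCC[C@H](CC(=O)OC)C1=C(OCOC)C(CC=C(C)C)=C(OCOC)C#C1 | intermediate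
20 | potassium (2R,3S)-8-[(3R)-1-methoxy-1-oxohexan-3-yl]-4-[methoxy(methyl)amino]-5,7-bis(methoxymethoxy)-2,3-dimethyl-6-(3-methylbut-2-en-1-yl)chroman-4-olate | CCC[C@H](CC(=O)OC)c1c(OCOC)c(CC=C(C)C)c(OCOC)c2c1O[C@H](C)[C@H](C)C2([O-])N(C)OC.[K+] | intermediate
21 | methyl (3R)-3-[(2R,3S)-5,7-bis(methoxymethoxy)-2,3-dimethyl-6-(3-methylbut-2-en-1-yl)-4-oxochroman-8-yl]hexanoate | CCC[C@H](CC(=O)OC)c1c(OCOC)c(CC=C(C)C)c(OCOC)c2c1O[C@H](C)[C@H](C)C2=O | intermediate
22 | methyl (3R)-3-[(2R,3S)-5,7-dihydroxy-2,3-dimethyl-6-(3-methylbut-2-en-1-yl)-4-oxochroman-8-yl]hexanoate | CCC[C@H](CC(=O)OC)c1c(O)c(CC=C(C)C)c(O)c2c1O[C@H](C)[C@H](C)C2=O | target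

Total step count: 11. Longest linear sequence: 9 steps (steps 3 to 11, from phloroglucinol); amide 4 is made in 2 steps and joins in step 10.

Steps most likely to fail

Step 10 (proposed new method). What may go wrong: addition of the alkoxide at C4a instead of C8a, because C8a is flanked by the branched side chain; protonation of the C4a carbanion before acyl capture; ester exchange between the alkoxide and the side-chain methyl ester; collapse of the hemiaminal in the flask followed by base-induced epimerisation at C3. The fallback uses known chemistry and sets out from 15. The phenol is deprotonated with MeMgCl and the iodide is exchanged with iPrMgCl·LiCl in THF at −30 °C. Addition of (E)-2-methylbut-2-enal should give the allylic alcohol methyl (3R)-3-[2-hydroxy-3-[(E)-1-hydroxy-2-methylbut-2-en-1-yl]-4,6-bis(methoxymethoxy)-5-(3-methylbut-2-en-1-yl)phenyl]hexanoate F1. Oxidation with MnO2 in CH2Cl2 should give the o-hydroxyaryl tigloyl ketone methyl (3R)-3-[2-hydroxy-4,6-bis(methoxymethoxy)-3-[(E)-2-methylbut-2-enoyl]-5-(3-methylbut-2-en-1-yl)phenyl]hexanoate F2. A cinchona-alkaloid-catalysed asymmetric intramolecular oxa-Michael addition (quinine or its pseudo-enantiomer, chosen for the 2R,3S product; a known way to cis-2,3-dimethylchromanones from o-tigloylphenols) then closes ring B and comes back to the route at 21.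

Step 9. What may go wrong: attack of butyllithium on the methyl ester in competition with iodine–lithium exchange, and lactonisation of the phenol or phenoxide onto the side-chain ester during silylation or before triflation. The fallback sets out from 15 and avoids organolithium reagents. Palladium-catalysed silylation of the aryl iodide with hexamethyldisilane (Pd2(dba)3, a biaryl phosphine, KF, DMPU) should give the C-silylated phenol 17 directly. Triflation with PhNTf2 and Cs2CO3 in MeCN at 0 °C then comes back to the route at 18; no new compound is made.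

Step 6. What may go wrong: low enantiofacial selectivity or low rate with the aliphatic enal and this hindered phenol, and a second alkylation at the remaining ortho position. The fallback sets out from 10. Magnesium-mediated ortho-formylation (MgCl2, Et3N, paraformaldehyde, THF, reflux) should give 6-hydroxy-2,4-bis(methoxymethoxy)-3-(3-methylbut-2-en-1-yl)benzaldehyde F3. Wittig olefination with Ph3P=CHCO2Me in hot N,N-diethylaniline, with lactonisation, should give 5,7-bis(methoxymethoxy)-6-(3-methylbut-2-en-1-yl)-2H-chromen-2-one F4. Copper-catalysed asymmetric conjugate addition of n-PrMgBr (CuBr·SMe2, a Josiphos-type ferrocenyl diphosphine whose enantiomer is chosen for the 4R product, t-BuOMe, −75 °C) then gives the lactone directly and comes back to the route at 13, so the lactol 12 and step 7 are bypassed.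

Further compounds
F1 | step 10 | methyl (3R)-3-[2-hydroxy-3-[(E)-1-hydroxy-2-methylbut-2-en-1-yl]-4,6-bis(methoxymethoxy)-5-(3-methylbut-2-en-1-yl)phenyl]hexanoate (both carbinol epimers) | CCC[C@H](CC(=O)OC)c1c(O)c(C(O)/C(C)=C/C)c(OCOC)c(CC=C(C)C)c1OCOC
F2 | step 10 | methyl (3R)-3-[2-hydroxy-4,6-bis(methoxymethoxy)-3-[(E)-2-methylbut-2-enoyl]-5-(3-methylbut-2-en-1-yl)phenyl]hexanoate | CCC[C@H](CC(=O)OC)c1c(O)c(C(=O)/C(C)=C/C)c(OCOC)c(CC=C(C)C)c1OCOC
F0 | step 9 | none | none
F3 | step 6 | 6-hydroxy-2,4-bis(methoxymethoxy)-3-(3-methylbut-2-en-1-yl)benzaldehyde | COCOc1cc(O)c(C=O)c(OCOC)c1CC=C(C)C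
F4 | step 6 | 5,7-bis(methoxymethoxy)-6-(3-methylbut-2-en-1-yl)-2H-chromen-2-one | O=C1C=Cc2c(OCOC)c(CC=C(C)C)c(OCOC)cc2O1
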